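**Plan**

Retrosynthesis: cut (i) the C10–O angelate ester, (ii) the C8=C9 double bond of the seven-membered ring, (iii) C9–C10 (vinyl + aldehyde), (iv) C4–isopropyl, (v) C5–C6 (aldol) and (vi) C1–CH3 (conjugate addition). This leads back to 3-(hydroxymethyl)cyclopent-2-en-1-one, 3-methylbut-3-en-1-ol and angelic acid.
Enabling feature: C8=C9 is the only endocyclic olefin. It is trisubstituted and lies in the seven-membered ring between the allylic C10 carbinol and C7H2, so the ring opens there into a vinyl carbinol arm on C1 and a methallyl carbinol arm on C5, trans on the cyclopentane.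
Forward: the five-membered ring is bought as an enone; C1, the C5/C6 arm, C4 and C10 are set on it in that order; ring-closing metathesis closes the seven-membered ring last; the angelate goes on at the end.
Stereochemistry: C1 from a chiral NHC–copper catalyst; C5 by attack anti to the silyloxymethyl group; C6 by the chair boron aldol; C4 by attack anti to the C5 arm; C10 by a chiral amino-alcohol zinc catalyst; the ring enforces the Z olefin; the angelate geometry comes from angelic acid.

Key step: step 10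

Remark: 3-(hydroxymethyl)cyclopent-2-en-1-one is taken as a catalogue compound. C1–C10 in the Why lines are daucane positions: C1 methyl-bearing ring-fusion carbon, C4 isopropyl carbinol, C5 ring-fusion CH, C6 benzoyloxy carbon, C7 CH2, C8=C9 olefin, C10 angeloyloxy carbon.

**Route**

Step 1
Reactants: 1 3-(hydroxymethyl)cyclopent-2-en-1-one
Product: 2 3-({[tri(propan-2-yl)silyl]oxy}methyl)cyclopent-2-en-1-one
Conditions: TIPSCl, imidazole, DMF, rt
Reagents that add atoms: chlorotri(propan-2-yl)silane, CC(C)[Si](Cl)(C(C)C)C(C)C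
Why: Imidazole-promoted silylation of a primary alcohol; the bulky silyl ether masks the future C10 oxygen and later shields one face of the ring.

Step 2
Reactants: 2 3-({[tri(propan-2-yl)silyl]oxy}methyl)cyclopent-2-en-1-one
Product: 4 triethyl{[(3S)-3-methyl-3-({[tri(propan-2-yl)silyl]oxy}methyl)cyclopent-1-en-1-yl]oxy}silane, via dimethylaluminium enolate 3 (not isolated)
Conditions: Me3Al (3 equiv), Cu(OTf)2 (5 mol %), chiral sulfonate-bridged NHC–Ag(I) complex (2.5 mol %), THF, −78 °C; then Et3SiOTf, −78 → 0 °C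
Reagents that add atoms: trimethylaluminium, C[Al](C)C; triethylsilyl trifluoromethanesulfonate, CC[Si](CC)(CC)OS(=O)(=O)C(F)(F)F
Why: NHC–copper-catalysed enantioselective conjugate addition of an alkylaluminium to a β-substituted cyclopentenone should create the quaternary centre C1 under catalyst control (ligand enantiomer chosen for methyl delivery to the Re face of the β-carbon, giving 3S), and O-silylation of the aluminium enolate fixes the enol double bond toward the carbon next to C1, which kinetic deprotonation of the ketone would not do.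

Step 3
Reactants: 5 3-methylbut-3-en-1-ol
Product: 6 3-methylbut-3-enal
Conditions: Dess–Martin periodinane, pyridine, CH2Cl2, 0 °C; cold filtered solution used at once
Reagents that add atoms: none
Why: Dess–Martin oxidation under buffered, non-basic conditions should give the β,γ-unsaturated aldehyde without conjugation to 3-methylbut-2-enal.

Step 4
Reactants: 4 triethyl{[(3S)-3-methyl-3-({[tri(propan-2-yl)silyl]oxy}methyl)cyclopent-1-en-1-yl]oxy}silane; 6 3-methylbut-3-enal
Product: 9 (2S,3S)-2-[(1S)-1-hydroxy-3-methylbut-3-en-1-yl]-3-methyl-3-({[tri(propan-2-yl)silyl]oxy}methyl)cyclopentan-1-one, via lithium enolate 7 (not isolated), via dicyclohexylboron enolate 8 (not isolated)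
Conditions: MeLi (1.0 equiv), THF, 0 °C; (c-C6H11)2BCl, −78 °C; then 6, −78 → −20 °C; pH 7 buffer, MeOH, 30% H2O2, 0 °C
Reagents that add atoms: none
Why: Cleavage of the silyl enol ether gives the regiodefined enolate, exchange to the ring-fixed (E)-boron enolate and a Zimmerman–Traxler chair should give the anti aldol (C5/C6), and the aldehyde should approach C5 anti to the silyloxymethyl group on the neighbouring quaternary carbon, so the new arm ends cis to the methyl group (2S and 1'S set here).

Step 5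
Reactants: 9 (2S,3S)-2-[(1S)-1-hydroxy-3-methylbut-3-en-1-yl]-3-methyl-3-({[tri(propan-2-yl)silyl]oxy}methyl)cyclopentan-1-one
Product: 10 (1R,2S,3S)-2-[(1S)-1-hydroxy-3-methylbut-3-en-1-yl]-3-methyl-1-(propan-2-yl)-3-({[tri(propan-2-yl)silyl]oxy}methyl)cyclopentan-1-ol
Conditions: i-PrMgCl (3.5 equiv), anhydrous CeCl3 (3.5 equiv), THF, −78 → −40 °C; aq NH4Cl
Reagents that add atoms: isopropylmagnesium chloride, CC(C)[Mg]Cl
Why: Organocerium addition suppresses enolisation and β-hydride reduction of the hindered ketone; after the first equivalent has deprotonated the hydroxyl, isopropyl should add to the carbonyl face anti to the C5 side chain of the chelated aldolate, giving the tertiary carbinol with OH cis to that chain (1R).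

Step 6
Reactants: 10 (1R,2S,3S)-2-[(1S)-1-hydroxy-3-methylbut-3-en-1-yl]-3-methyl-1-(propan-2-yl)-3-({[tri(propan-2-yl)silyl]oxy}methyl)cyclopentan-1-ol
Product: 11 (1S)-1-[(1S,2R,5S)-2-hydroxy-5-methyl-2-(propan-2-yl)-5-({[tri(propan-2-yl)silyl]oxy}methyl)cyclopentyl]-3-methylbut-3-en-1-yl benzoate
Conditions: BzCl, pyridine, DMAP (cat.), CH2Cl2, 0 °C → rt
Reagents that add atoms: benzoyl chloride, O=C(Cl)c1ccccc1
Why: DMAP-catalysed acylation should take the secondary carbinol only, the tertiary one being inert under these conditions.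

Step 7
Reactants: 11 (1S)-1-[(1S,2R,5S)-2-hydroxy-5-methyl-2-(propan-2-yl)-5-({[tri(propan-2-yl)silyl]oxy}methyl)cyclopentyl]-3-methylbut-3-en-1-yl benzoate
Product: 12 (1S)-1-[(1S,2R,5S)-2-hydroxy-5-(hydroxymethyl)-5-methyl-2-(propan-2-yl)cyclopentyl]-3-methylbut-3-en-1-yl benzoate
Conditions: HF·pyridine, pyridine, THF, 0 °C → rt
Reagents that add atoms: none
Why: Buffered fluoride cleaves the primary silyl ether and should leave the benzoate, the tertiary alcohol and the 1,1-disubstituted alkene untouched.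

Step 8
Reactants: 12 (1S)-1-[(1S,2R,5S)-2-hydroxy-5-(hydroxymethyl)-5-methyl-2-(propan-2-yl)cyclopentyl]-3-methylbut-3-en-1-yl benzoate
Product: 13 (1S)-1-[(1S,2S,5R)-2-formyl-5-hydroxy-2-methyl-5-(propan-2-yl)cyclopentyl]-3-methylbut-3-en-1-yl benzoate
Conditions: Dess–Martin periodinane, pyridine, CH2Cl2, 0 °C → rt
Reagents that add atoms: none
Why: Dess–Martin oxidation of the neopentyl primary alcohol gives a non-enolisable aldehyde; the tertiary hydroxyl is inert and stands trans to the formyl group, so no lactol can form.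

Step 9
Reactants: 13 (1S)-1-[(1S,2S,5R)-2-formyl-5-hydroxy-2-methyl-5-(propan-2-yl)cyclopentyl]-3-methylbut-3-en-1-yl benzoate
Product: 14 (1S)-1-[(1S,2R,5S)-2-hydroxy-5-[(1R)-1-hydroxyprop-2-en-1-yl]-5-methyl-2-(propan-2-yl)cyclopentyl]-3-methylbut-3-en-1-yl benzoate
Conditions: vinylmagnesium bromide + ZnCl2 (2:1), salts precipitated with 1,4-dioxane, giving divinylzinc in toluene; (+)-DAIB (15 mol %), toluene, 0 °C; aq NH4Cl
Reagents that add atoms: divinylzinc, C=C[Zn]C=C
Why: Amino-alcohol-catalysed alkenylzinc addition to an aldehyde: the chiral zinc aminoalkoxide should deliver vinyl to the Re face of the formyl group and set C10 as R by reagent control, the Felkin bias of this α-quaternary aldehyde being small (it distinguishes only ring CH2 from CH3); the organozinc tolerates the benzoate and merely deprotonates the tertiary alcohol.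

Step 10
Reactants: 14 (1S)-1-[(1S,2R,5S)-2-hydroxy-5-[(1R)-1-hydroxyprop-2-en-1-yl]-5-methyl-2-(propan-2-yl)cyclopentyl]-3-methylbut-3-en-1-yl benzoate
Product: 15 (3R,3aS,4S,8R,8aS)-3,8-dihydroxy-6,8a-dimethyl-3-(propan-2-yl)-1,2,3,3a,4,5,8,8a-octahydroazulen-4-yl benzoate
Conditions: Hoveyda–Grubbs II (10 mol %), 1,4-benzoquinone (20 mol %), toluene (0.005 M), 80 °C, argon sparge
Reagents that add atoms: none
Why: Ring-closing olefin metathesis (Chauvin mechanism): the ruthenium alkylidene loads on the monosubstituted C9 vinyl group, adds across the 1,1-disubstituted C8 methylidene in an intramolecular [2+2] step, and the ruthenacyclobutane collapses to the cycloalkene and a ruthenium methylidene that leaves as ethene. The closest known reaction type is RCM of an allylic-alcohol vinyl group with a gem-disubstituted alkene to give a trisubstituted cycloheptene fused to a cyclopentane. The seven-membered ring is closed by creating the endocyclic C8=C9 bond; the diene has no third alkene, so no other ring size can arise. No stereocentre is formed, the five existing ones are untouched, and the ring size enforces the Z geometry. The step needs cyclisation to win over oligomerisation and over Ru–H isomerisation of the allylic alcohol: the two arms are held trans-vicinal on the cyclopentane next to the quaternary C1 (Thorpe–Ingold pre-organisation, unstrained trans-fused product), the free allylic hydroxyl assists the catalyst, and high dilution with benzoquinone should suppress the side paths.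

Step 11
Reactants: 15 (3R,3aS,4S,8R,8aS)-3,8-dihydroxy-6,8a-dimethyl-3-(propan-2-yl)-1,2,3,3a,4,5,8,8a-octahydroazulen-4-yl benzoate; 16 (2Z)-2-methylbut-2-enoic acid (angelic acid)
Product: 18 (3R,3aS,4S,8R,8aS)-3-hydroxy-6,8a-dimethyl-8-{[(2Z)-2-methylbut-2-enoyl]oxy}-3-(propan-2-yl)-1,2,3,3a,4,5,8,8a-octahydroazulen-4-yl benzoate, via angelic 2,4,6-trichlorobenzoic anhydride 17 (not isolated)
Conditions: 16, 2,4,6-trichlorobenzoyl chloride, Et3N, toluene, rt; then 15, 80 °C (no DMAP)
Reagents that add atoms: none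
Why: Yamaguchi mixed-anhydride acylation without DMAP is the standard way to form angelates without Z-to-E isomerisation; only the secondary allylic hydroxyl should react, the tertiary one staying free.

**Compound list**

1 | 3-(hydroxymethyl)cyclopent-2-en-1-one | O=C1C=C(CO)CC1 | starting material
2 | 3-({[tri(propan-2-yl)silyl]oxy}methyl)cyclopent-2-en-1-one | O=C1C=C(CO[Si](C(C)C)(C(C)C)C(C)C)CC1 | intermediate
3 | dimethylaluminium enolate: dimethyl{[(3S)-3-methyl-3-({[tri(propan-2-yl)silyl]oxy}methyl)cyclopent-1-en-1-yl]oxy}alumane | C[Al](C)OC1=C[C@@](C)(CO[Si](C(C)C)(C(C)C)C(C)C)CC1 | intermediate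
4 | triethyl{[(3S)-3-methyl-3-({[tri(propan-2-yl)silyl]oxy}methyl)cyclopent-1-en-1-yl]oxy}silane | CC[Si](CC)(CC)OC1=C[C@@](C)(CO[Si](C(C)C)(C(C)C)C(C)C)CC1 | intermediate
5 | 3-methylbut-3-en-1-ol | C=C(C)CCO | starting material
6 | 3-methylbut-3-enal | C=C(C)CC=O | intermediate
7 | lithium enolate: lithium (3S)-3-methyl-3-({[tri(propan-2-yl)silyl]oxy}methyl)cyclopent-1-en-1-olate | [Li]OC1=C[C@@](C)(CO[Si](C(C)C)(C(C)C)C(C)C)CC1 | intermediate
8 | dicyclohexylboron enolate: dicyclohexyl{[(3S)-3-methyl-3-({[tri(propan-2-yl)silyl]oxy}methyl)cyclopent-1-en-1-yl]oxy}borane | C1CCCCC1B(OC2=C[C@@](C)(CO[Si](C(C)C)(C(C)C)C(C)C)CC2)C3CCCCC3 | intermediate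
9 | (2S,3S)-2-[(1S)-1-hydroxy-3-methylbut-3-en-1-yl]-3-methyl-3-({[tri(propan-2-yl)silyl]oxy}methyl)cyclopentan-1-one | C=C(C)C[C@H](O)[C@H]1C(=O)CC[C@]1(C)CO[Si](C(C)C)(C(C)C)C(C)C | intermediate
10 | (1R,2S,3S)-2-[(1S)-1-hydroxy-3-methylbut-3-en-1-yl]-3-methyl-1-(propan-2-yl)-3-({[tri(propan-2-yl)silyl]oxy}methyl)cyclopentan-1-ol | C=C(C)C[C@H](O)[C@H]1[C@](O)(C(C)C)CC[C@]1(C)CO[Si](C(C)C)(C(C)C)C(C)C | intermediate
11 | (1S)-1-[(1S,2R,5S)-2-hydroxy-5-methyl-2-(propan-2-yl)-5-({[tri(propan-2-yl)silyl]oxy}methyl)cyclopentyl]-3-methylbut-3-en-1-yl benzoate | C=C(C)C[C@H](OC(=O)c1ccccc1)[C@H]2[C@](O)(C(C)C)CC[C@]2(C)CO[Si](C(C)C)(C(C)C)C(C)C | intermediate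
12 | (1S)-1-[(1S,2R,5S)-2-hydroxy-5-(hydroxymethyl)-5-methyl-2-(propan-2-yl)cyclopentyl]-3-methylbut-3-en-1-yl benzoate | C=C(C)C[C@H](OC(=O)c1ccccc1)[C@H]2[C@](O)(C(C)C)CC[C@]2(C)CO | intermediate
13 | (1S)-1-[(1S,2S,5R)-2-formyl-5-hydroxy-2-methyl-5-(propan-2-yl)cyclopentyl]-3-methylbut-3-en-1-yl benzoate | C=C(C)C[C@H](OC(=O)c1ccccc1)[C@H]2[C@](O)(C(C)C)CC[C@]2(C)C=O | intermediate
14 | (1S)-1-[(1S,2R,5S)-2-hydroxy-5-[(1R)-1-hydroxyprop-2-en-1-yl]-5-methyl-2-(propan-2-yl)cyclopentyl]-3-methylbut-3-en-1-yl benzoate | C=C(C)C[C@H](OC(=O)c1ccccc1)[C@H]2[C@](O)(C(C)C)CC[C@]2(C)[C@H](O)C=C | intermediate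
15 | (3R,3aS,4S,8R,8aS)-3,8-dihydroxy-6,8a-dimethyl-3-(propan-2-yl)-1,2,3,3a,4,5,8,8a-octahydroazulen-4-yl benzoate | O[C@@H]1C=C(C)C[C@H](OC(=O)c2ccccc2)[C@@H]2[C@]1(C)CC[C@@]2(O)C(C)C | intermediate
16 | (2Z)-2-methylbut-2-enoic acid (angelic acid) | C/C=C(/C)C(=O)O | starting material
17 | (2Z)-2-methylbut-2-enoic 2,4,6-trichlorobenzoic anhydride | C/C=C(/C)C(=O)OC(=O)c1c(Cl)cc(Cl)cc1Cl | intermediate
18 | (3R,3aS,4S,8R,8aS)-3-hydroxy-6,8a-dimethyl-8-{[(2Z)-2-methylbut-2-enoyl]oxy}-3-(propan-2-yl)-1,2,3,3a,4,5,8,8a-octahydroazulen-4-yl benzoate | C/C=C(/C)C(=O)O[C@@H]1C=C(C)C[C@H](OC(=O)c2ccccc2)[C@@H]2[C@]1(C)CC[C@@]2(O)C(C)C | target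

**Count and risks**

Total steps: 11. Longest linear sequence: 10 (steps 1, 2 and 4–11; step 3 makes the aldehyde partner).

Most likely to fail, step 4: the aldehyde may add to both faces of the enolate because the unbranched silyloxymethyl group shields its face too weakly, and the β,γ-unsaturated aldehyde may conjugate before it reacts. The fallback replaces the shield by a branched one and sets out from 1. Manganese dioxide in CH2Cl2 oxidises 1 to 3-oxocyclopent-1-ene-1-carbaldehyde F1. Ethane-1,2-diol with PPTS (benzene, water removal) should acetalise only the aldehyde and give 3-(1,3-dioxolan-2-yl)cyclopent-2-en-1-one F2. The conjugate addition and silylation of step 2 give the triethylsilyl enol ether F3. The boron aldol of step 4 with 6, now facing a branched dioxolanyl group on the quaternary carbon, gives the dioxolanyl aldol F4. The organocerium addition of step 5 gives the dioxolanyl diol F5, and benzoylation as in step 6 gives the dioxolanyl benzoate F6. Acetal hydrolysis (PPTS, acetone–water, 50 °C) returns the route at aldehyde 13 and makes steps 7 and 8 unnecessary.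

Second, step 5: enolisation, reduction by β-hydride transfer or retro-aldol cleavage may outrun addition of the branched nucleophile to the hindered ketone. The fallback uses an sp2 nucleophile and a masked side-chain alkene and sets out from 4. The enolate sequence of step 4 is run with (2-methyl-1,3-dioxolan-2-yl)acetaldehyde in place of 6 and gives the ketal-protected aldol F7. Isopropenylmagnesium bromide with CeCl3 (no transferable β-hydride, smaller than isopropyl) gives the isopropenyl carbinol F8. Hydrogenation (H2, PtO2, EtOAc), possible because no other alkene is present, gives the isopropyl carbinol F9. PPTS in wet acetone unmasks the methyl ketone F10. Lombardo methylenation (Zn, CH2Br2, TiCl4, THF) turns the ketone into the 1,1-disubstituted alkene and returns the route at diol 10.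

Third, step 9: addition to the hindered neopentyl aldehyde may be slow, and background addition through the substrate-derived zinc alkoxide may erode the catalyst-controlled facial selectivity. The fallback sets C10 by reduction instead of addition and sets out from 13. Nozaki–Hiyama–Kishi vinylation (vinyl bromide, CrCl2, NiCl2 cat., DMSO) gives 14 together with its C10 epimer, the (1S)-hydroxyallyl compound F11. Dess–Martin oxidation of the mixture gives the vinyl ketone F12. Corey–Bakshi–Shibata reduction ((S)-Me-CBS, catecholborane, toluene, −78 °C; the quaternary carbon is the large group) should return the route at 14.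

Further compounds
F1 | step 4 | 3-oxocyclopent-1-ene-1-carbaldehyde | O=CC1=CC(=O)CC1
F2 | step 4 | 3-(1,3-dioxolan-2-yl)cyclopent-2-en-1-one | O=C1C=C(C2OCCO2)CC1
F3 | step 4 | triethyl{[(3S)-3-(1,3-dioxolan-2-yl)-3-methylcyclopent-1-en-1-yl]oxy}silane | CC[Si](CC)(CC)OC1=C[C@@](C)(C2OCCO2)CC1
F4 | step 4 | (2S,3S)-3-(1,3-dioxolan-2-yl)-2-[(1S)-1-hydroxy-3-methylbut-3-en-1-yl]-3-methylcyclopentan-1-one | C=C(C)C[C@H](O)[C@H]1C(=O)CC[C@]1(C)C2OCCO2
F5 | step 4 | (1R,2S,3S)-3-(1,3-dioxolan-2-yl)-2-[(1S)-1-hydroxy-3-methylbut-3-en-1-yl]-3-methyl-1-(propan-2-yl)cyclopentan-1-ol | C=C(C)C[C@H](O)[C@H]1[C@](O)(C(C)C)CC[C@]1(C)C2OCCO2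
F6 | step 4 | benzoate of F5 at the secondary hydroxyl (dioxolanyl analogue of 11) | C=C(C)C[C@H](OC(=O)c1ccccc1)[C@H]2[C@](O)(C(C)C)CC[C@]2(C)C3OCCO3
F7 | step 5 | (2S,3S)-2-[(1S)-1-hydroxy-2-(2-methyl-1,3-dioxolan-2-yl)ethyl]-3-methyl-3-({[tri(propan-2-yl)silyl]oxy}methyl)cyclopentan-1-one | CC1(C[C@H](O)[C@H]2C(=O)CC[C@]2(C)CO[Si](C(C)C)(C(C)C)C(C)C)OCCO1
F8 | step 5 | isopropenyl carbinol from F7 (prop-1-en-2-yl in place of the isopropyl group of F9, same spatial arrangement) | CC1(C[C@H](O)[C@H]2[C@](O)(C(C)=C)CC[C@]2(C)CO[Si](C(C)C)(C(C)C)C(C)C)OCCO1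
F9 | step 5 | (1R,2S,3S)-2-[(1S)-1-hydroxy-2-(2-methyl-1,3-dioxolan-2-yl)ethyl]-3-methyl-1-(propan-2-yl)-3-({[tri(propan-2-yl)silyl]oxy}methyl)cyclopentan-1-ol | CC1(C[C@H](O)[C@H]2[C@](O)(C(C)C)CC[C@]2(C)CO[Si](C(C)C)(C(C)C)C(C)C)OCCO1
F10 | step 5 | (4S)-4-hydroxy-4-[(1S,2R,5S)-2-hydroxy-5-methyl-2-(propan-2-yl)-5-({[tri(propan-2-yl)silyl]oxy}methyl)cyclopentyl]butan-2-one | CC(=O)C[C@H](O)[C@H]1[C@](O)(C(C)C)CC[C@]1(C)CO[Si](C(C)C)(C(C)C)C(C)C
F11 | step 9 | C10 epimer of 14 with a (1S)-1-hydroxyprop-2-en-1-yl group | C=C(C)C[C@H](OC(=O)c1ccccc1)[C@H]2[C@](O)(C(C)C)CC[C@]2(C)[C@@H](O)C=C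
F12 | step 9 | (1S)-1-[(1S,2R,5S)-2-hydroxy-5-methyl-5-(prop-2-enoyl)-2-(propan-2-yl)cyclopentyl]-3-methylbut-3-en-1-yl benzoate | C=C(C)C[C@H](OC(=O)c1ccccc1)[C@H]2[C@](O)(C(C)C)CC[C@]2(C)C(=O)C=C
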